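The route rests on disconnecting N1–C7a of the pyrrole ring. With bromine on both C4 and C7 of ring A (the benzene ring), the matching 2,5-dibromophenyl precursor has only one ortho carbon that still bears hydrogen. That carbon becomes C7a, so closure by a side-chain nitrogen is regiochemically unambiguous. Heating methyl (2Z)-2-azido-3-(2,5-dibromophenyl)prop-2-enoate, made in one condensation from 2,5-dibromobenzaldehyde and methyl azidoacetate, expels N2 and closes the pyrrole ring in one operation with both benzo bromines in place. The C2 ester is then hydrolysed and exchanged for bromine by ipso-bromodecarboxylation, together with bromination at C3.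

Key step: step 2

Assumption: the vinyl nitrene of step 2 is a transient open-shell species and carries no number; the closed-shell species that form in the flask are numbered.

Step 1
Reactants: 1 2,5-dibromobenzaldehyde; 2 methyl azidoacetate
Product: 4 methyl (2Z)-2-azido-3-(2,5-dibromophenyl)prop-2-enoate, via aldol adduct 3 (not isolated)
Conditions: NaOMe (4 equiv), 2 (4 equiv), MeOH/THF, −15 °C to 0 °C; cold aq. NH4Cl quench; product kept cold and dark
Reagents that add atoms: none
Why: Knoevenagel-type aldol condensation (first stage of the Hemetsberger–Knittel sequence), in which methoxide deprotonates the azido ester, the carbanion adds to the non-enolisable aldehyde to give 3, and E1cB loss of hydroxide should give the conjugated vinyl azide as the thermodynamically preferred Z isomer (aryl trans to the ester), while the low temperature protects the base-labile azide and the matching methyl ester/methoxide pair makes ester exchange degenerate.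

Step 2
Reactants: 4 methyl (2Z)-2-azido-3-(2,5-dibromophenyl)prop-2-enoate
Product: 7 methyl 4,7-dibromo-1H-indole-2-carboxylate, via 2H-azirine ester 5 (not isolated), via 7aH-indole ester 6 (not isolated)
Conditions: xylene (0.05 M), reflux (about 140 °C), slow addition of 4, under N2
Reagents that add atoms: none
Why: Heat drives N2 out of the vinyl azide and leaves a singlet vinyl nitrene in equilibrium with the 2H-azirine 5, which serves as a reservoir and reopens at this temperature. The closest known reaction type is the Hemetsberger–Knittel indole-2-carboxylate synthesis, applied here directly to a 2,5-dihalogenated arene. The pyrrole ring closes by a five-atom, six-electron electrocyclisation in which the nitrene nitrogen, the C2=C3 bond and the C3a=C7a bond of the arene combine to form N1–C7a, giving the non-aromatic 7aH-indole 6. A suprafacial 1,5-hydrogen shift from C7a to N1 then restores the benzene ring and should deliver the 1H-indole; no stereocentre reaches the product, because the sp3 centre of 6 is erased in this shift. The selectivity needed is closure at the hydrogen-bearing ortho carbon (C6 of the aryl ring) and not at the brominated one (C2); the substrate secures it because closure at C–Br gives a species with no hydrogen to shift that cannot rearomatise directly, whereas C–H closure aromatises irreversibly and places the bromines at C4 and C7. High dilution and slow addition should keep bimolecular decay of nitrene and azirine slower than the intramolecular closure.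

Step 3
Reactants: 7 methyl 4,7-dibromo-1H-indole-2-carboxylate
Product: 9 4,7-dibromo-1H-indole-2-carboxylic acid, via lithium carboxylate 8 (not isolated)
Conditions: LiOH·H2O (3 equiv), THF/MeOH/H2O, 40 °C; then 1 M HCl, 0 °C, pH 2
Reagents that add atoms: lithium hydroxide (used as the monohydrate), [Li+].[OH-]
Why: Saponification by acyl–oxygen cleavage (BAc2) should give the lithium carboxylate 8 and, after acidification, the free acid, since the aryl bromides are inert to hydroxide at this temperature and the indole N–H is at most deprotonated reversibly.

Step 4
Reactants: 9 4,7-dibromo-1H-indole-2-carboxylic acid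
Product: 11 2,3,4,7-tetrabromo-1H-indole, via 3-bromo acid 10 (not isolated)
Conditions: NBS (2.1 equiv), LiOAc (0.2 equiv), dry DMF, 0 °C to 40 °C, dark; aq. Na2S2O3/NaHCO3 work-up
Reagents that add atoms: N-bromosuccinimide, O=C1CCC(=O)N1Br
Why: Electrophilic aromatic bromination at C3, the most nucleophilic carbon of the indole, gives 10, and a second bromonium transfer to the carboxyl-bearing C2 of its carboxylate followed by loss of CO2 from the σ-complex (ipso-bromodecarboxylation, the halodecarboxylation known for indole- and pyrrole-2-carboxylic acids) should restore the aromatic ring as the 2,3-dibromide, while NBS releases neutral succinimide instead of HBr and the dry medium withholds the water that oxindole formation would need.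

Compound list
1 | 2,5-dibromobenzaldehyde | O=Cc1cc(Br)ccc1Br | starting material
2 | methyl azidoacetate | COC(=O)CN=[N+]=[N-] | starting material
3 | methyl 2-azido-3-(2,5-dibromophenyl)-3-hydroxypropanoate (aldol adduct, mixture of racemic diastereomers, not isolated) | COC(=O)C(N=[N+]=[N-])C(O)c1cc(Br)ccc1Br | intermediate
4 | methyl (2Z)-2-azido-3-(2,5-dibromophenyl)prop-2-enoate | COC(=O)/C(N=[N+]=[N-])=C/c1cc(Br)ccc1Br | intermediate
5 | methyl 2-(2,5-dibromophenyl)-2H-azirine-3-carboxylate (racemic, not isolated) | COC(=O)C1=NC1c1cc(Br)ccc1Br | intermediate
6 | methyl 4,7-dibromo-7aH-indole-2-carboxylate (racemic, not isolated) | COC(=O)C1=NC2C(Br)=CC=C(Br)C2=C1 | intermediate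
7 | methyl 4,7-dibromo-1H-indole-2-carboxylate | COC(=O)c1cc2c(Br)ccc(Br)c2[nH]1 | intermediate
8 | lithium 4,7-dibromo-1H-indole-2-carboxylate (not isolated) | [Li+].[O-]C(=O)c1cc2c(Br)ccc(Br)c2[nH]1 | intermediate
9 | 4,7-dibromo-1H-indole-2-carboxylic acid | OC(=O)c1cc2c(Br)ccc(Br)c2[nH]1 | intermediate
10 | 3,4,7-tribromo-1H-indole-2-carboxylic acid (not isolated) | OC(=O)c1[nH]c2c(Br)ccc(Br)c2c1Br | intermediate
11 | 2,3,4,7-tetrabromo-1H-indole | Brc1[nH]c2c(Br)ccc(Br)c2c1Br | target

Total step count: 4
Longest linear sequence: 4 steps (1 → 4 → 7 → 9 → 11)

Steps most likely to fail, in order of risk

Step 4. The ipso attack at C2 may be slow on an indole deactivated by the benzo bromines, so the reaction may stall after C3 bromination, or excess reagent may over-oxidise the 2,3-dibromoindole. The fallback separates carboxyl removal from bromination. It sets out from acid 9. Protodecarboxylation with Cu powder in quinoline at about 200 °C (or catalytic Ag2CO3 and AcOH in DMSO at 120 °C) should give 4,7-dibromo-1H-indole F1. NBS (1.0 equiv) in DMF at 0 °C should brominate C3 to give 3,4,7-tribromo-1H-indole F2. A second equivalent of NBS in THF at room temperature should then brominate C2, by attack at C3, 1,2-shift of bromine and loss of a proton. The fallback returns to the route at target 11.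

Step 2. Bimolecular decay of the free nitrene and of the azirine (oligomerisation, tar) may outrun a closure that is hindered by the bromine next to the reacting C–H. The fallback replaces the free nitrene by a metal-bound nitrenoid and keeps the same N1–C7a bond formation. It sets out from 4, which is treated with Rh2(O2CC3F7)4 (3–5 mol %) in toluene at 40–60 °C. The dirhodium carboxylate should bind the azide, release N2 and deliver the nitrogen to the ortho C–H carbon by electrophilic amination well below the temperature of thermolysis. It returns to the route at 7 and makes no compound outside the list (F0).

Step 1. The condensation may stop at the aldol stage, and the α-azido carbanion may decompose by loss of N2 before elimination occurs. The fallback splits addition and elimination. It sets out from 1 and 2. Addition at −30 °C with NaOMe (1.2 equiv) in MeOH/THF and a cold aq. NH4Cl quench should allow aldol adduct 3 to be isolated. MsCl and Et3N (2.5 equiv) in CH2Cl2 at −30 °C to room temperature should convert 3 into its mesylate, methyl 2-azido-3-(2,5-dibromophenyl)-3-[(methylsulfonyl)oxy]propanoate F3. This should undergo E1cB elimination in the same flask and rejoin the route at 4.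

Further compounds
F1 | step 4 | 4,7-dibromo-1H-indole | Brc1ccc(Br)c2[nH]ccc12
F2 | step 4 | 3,4,7-tribromo-1H-indole | Brc1c[nH]c2c(Br)ccc(Br)c12
F0 | step 2 | none | none
F3 | step 1 | methyl 2-azido-3-(2,5-dibromophenyl)-3-[(methylsulfonyl)oxy]propanoate (mixture of racemic diastereomers) | COC(=O)C(N=[N+]=[N-])C(OS(C)(=O)=O)c1cc(Br)ccc1Br
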